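## Retrosynthetic overview

1. C13–Br is installed last by SN2 bromination (inversion) of a (13S)-allylic alcohol; the C1–C4 (Z)-enyne comes from cross-metathesis on a C5 allyl group; the C11=C12 (Z)-alkene comes from semi-hydrogenation of an alkyne.
2. The oxolane is the only ring and is formed once (step 8) from the acyclic trans-epoxide 11: Br+ adds to the (Z)-C9=C10 alkene, the epoxide oxygen closes O–C10, and chloride opens the resulting epoxonium ion at C6. This new step sets C9–Br, C10–O and C6–Cl together.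
3. Epoxide 11 comes from the (R)-α-chloroaldehyde 8 plus an allyl unit (Cornforth-matched allylboration, then Williamson closure).
4. Aldehyde 7 comes from Sonogashira coupling of (Z)-5-iodopent-4-en-1-ol with silylated (S)-pent-1-yn-3-ol, which supplies C13.

Assumption: carbons are numbered C1–C15 from the terminal alkyne carbon along the chain (ring oxygen between C7 and C10), and (S)-pent-1-yn-3-ol is bought enantiopure.

## Route

Step 1
Reactants: 1 pent-4-yn-1-ol
Product: 2 5-iodopent-4-yn-1-ol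
Conditions: NIS, AgNO3 (10 mol%), acetone, rt, dark
Reagents that add atoms: N-iodosuccinimide, O=C1CCC(=O)N1I
Why: Silver-catalysed electrophilic iodination of the terminal alkyne C–H (via the silver acetylide) is clean beside a free primary alcohol and creates no stereocentre.

Step 2
Reactants: 2 5-iodopent-4-yn-1-ol
Product: 3 (Z)-5-iodopent-4-en-1-ol
Conditions: 2-nitrobenzenesulfonyl hydrazide, Et3N, THF/i-PrOH, rt
Reagents that add atoms: none
Why: Diimide semi-reduction: diimide generated in the flask adds two hydrogens syn to the iodoalkyne, which fixes the Z geometry of the iodoalkene.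

Step 3
Reactants: 4 (S)-pent-1-yn-3-ol
Product: 5 tert-butyldimethyl{[(3S)-pent-1-yn-3-yl]oxy}silane
Conditions: TBSCl, imidazole, DMF, rt
Reagents that add atoms: tert-butyldimethylsilyl chloride, CC(C)(C)[Si](C)(C)Cl
Why: Standard silylation of a secondary alcohol leaves the purchased stereocentre (future C13) untouched.

Step 4
Reactants: 3 (Z)-5-iodopent-4-en-1-ol; 5 tert-butyldimethyl{[(3S)-pent-1-yn-3-yl]oxy}silane
Product: 6 (4Z,8S)-8-[(tert-butyldimethylsilyl)oxy]dec-4-en-6-yn-1-ol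
Conditions: PdCl2(PPh3)2 (3 mol%), CuI (6 mol%), Et3N, THF, rt
Reagents that add atoms: none
Why: Sonogashira coupling of an alkenyl iodide with a terminal alkyne proceeds with retention of the Z geometry and tolerates the free alcohol.

Step 5
Reactants: 6 (4Z,8S)-8-[(tert-butyldimethylsilyl)oxy]dec-4-en-6-yn-1-ol
Product: 7 (4Z,8S)-8-[(tert-butyldimethylsilyl)oxy]dec-4-en-6-ynal
Conditions: Dess–Martin periodinane, NaHCO3, CH2Cl2, 0 °C to rt
Reagents that add atoms: none
Why: Buffered Dess–Martin oxidation gives the aldehyde without moving the skipped (Z)-alkene into conjugation.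

Step 6
Reactants: 7 (4Z,8S)-8-[(tert-butyldimethylsilyl)oxy]dec-4-en-6-ynal
Product: 8 (2R,4Z,8S)-8-[(tert-butyldimethylsilyl)oxy]-2-chlorodec-4-en-6-ynal
Conditions: NCS, (2S,5S)-2,5-diphenylpyrrolidine (10 mol%), CH2Cl2, −20 to 0 °C; short silica plug, used at once
Reagents that add atoms: N-chlorosuccinimide, O=C1CCC(=O)N1Cl
Why: Organocatalytic enamine α-chlorination: the phenyl group next to the (E)-enamine carbon blocks one face, so chlorine is delivered to the other and sets the (R)-chloride (this catalyst antipode is chosen for that sense).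

Step 7
Reactants: 8 (2R,4Z,8S)-8-[(tert-butyldimethylsilyl)oxy]-2-chlorodec-4-en-6-ynal
Product: 11 (2S,3S)-2-(prop-2-en-1-yl)-3-[(2Z,6S)-6-[(tert-butyldimethylsilyl)oxy]oct-2-en-4-yn-1-yl]oxirane, via pinacol borate ester 9 (not isolated), via anti-chlorohydrin 10 (not isolated)
Conditions: allylB(pin), (S)-TRIP phosphoric acid (5 mol%), PhMe, −30 °C; then K2CO3, MeOH, rt
Reagents that add atoms: allylboronic acid pinacol ester, C=CCB1OC(C)(C)C(C)(C)O1
Why: Chiral phosphoric acid-catalysed allylboration through a chair transition state adds allyl to the Si face, which is also the Cornforth-preferred face (C–Cl anti to C=O), giving the anti (6S,7R)-chlorohydrin; methanolysis of the borate and Williamson closure with inversion at C7 then give the trans (6S,7S)-epoxide.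

Step 8
Reactants: 11 (2S,3S)-2-(prop-2-en-1-yl)-3-[(2Z,6S)-6-[(tert-butyldimethylsilyl)oxy]oct-2-en-4-yn-1-yl]oxirane
Product: 14 (2R,3R,5S)-3-bromo-5-[(1R)-1-chlorobut-3-en-1-yl]-2-[(3S)-3-[(tert-butyldimethylsilyl)oxy]pent-1-yn-1-yl]oxolane, via bromonium ion 12 (not isolated), via epoxonium ion 13 (not isolated)
Conditions: NBS (1.05 equiv), Et4NCl (2 equiv), HFIP/CH2Cl2 (1:1), 4 Å MS, −20 °C
Reagents that add atoms: N-bromosuccinimide, O=C1CCC(=O)N1Br; tetraethylammonium chloride, CC[N+](CC)(CC)CC.[Cl-]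
Why: Proposed new method: NBS activated by HFIP transfers Br+ reversibly to the alkenes, and only the bromonium ion on the (Z)-C9=C10 enyne alkene has an internal nucleophile, the epoxide oxygen, which attacks the propargylic carbon C10 in a 5-endo anti fashion (attack at C9 would give a strained four-membered ring, and attack on the terminal alkene would have to be anti-Markovnikov) to give the 2-oxoniabicyclo[3.1.0]hexane ion 13, in which Br and the alkynyl group are cis by stereospecific anti addition to the Z-alkene and both lie opposite the epoxide carbon C6 because the other transition state eclipses the C10 substituent with the O–C6 bond (this sets the 2,5-trans relationship, whereas a free C7 hydroxyl would be expected to follow the usual chair-like 5-endo path to the 2,5-cis isomer and could also cyclise 5-exo onto C3=C4); chloride, whose attack on the bromonium ion is damped by HFIP solvation, then opens the strained three-membered ring at the exocyclic carbon C6 with inversion (6S to 6R), preferred over C7 (backside shielded by the oxolane) and over C10 (no strain release); the closest known reaction type is the bromonium-initiated epoxide-opening cascade in HFIP and the 5-exo bromonium/epoxide participation with capture of the oxonium ion by an external nucleophile, which has not been shown in the 5-endo mode, on a conjugated enyne, or with chloride delivered to a trans-disubstituted epoxide carbon.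

Step 9
Reactants: 14 (2R,3R,5S)-3-bromo-5-[(1R)-1-chlorobut-3-en-1-yl]-2-[(3S)-3-[(tert-butyldimethylsilyl)oxy]pent-1-yn-1-yl]oxolane
Product: 15 (2R,3R,5S)-3-bromo-5-[(1R)-1-chlorobut-3-en-1-yl]-2-[(1Z,3S)-3-[(tert-butyldimethylsilyl)oxy]pent-1-en-1-yl]oxolane
Conditions: H2 (1 atm), Lindlar catalyst (Pd on CaCO3 poisoned with Pb(OAc)2), quinoline, EtOAc, rt, stopped at 1 equiv H2
Reagents that add atoms: none
Why: Lindlar semi-hydrogenation adds H2 syn to the only alkyne to give the (Z)-C11=C12 alkene, while the terminal alkene and the secondary C–Br and C–Cl bonds survive under quinoline poisoning and uptake control.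

Step 10
Reactants: 16 ethynyltriisopropylsilane; 17 bromoethene
Product: 18 (but-3-en-1-yn-1-yl)triisopropylsilane
Conditions: Pd(PPh3)4 (2 mol%), CuI (4 mol%), Et2NH, THF, 0 °C to rt
Reagents that add atoms: none
Why: Sonogashira coupling of vinyl bromide with the silylacetylene gives the conjugated enyne partner.

Step 11
Reactants: 15 (2R,3R,5S)-3-bromo-5-[(1R)-1-chlorobut-3-en-1-yl]-2-[(1Z,3S)-3-[(tert-butyldimethylsilyl)oxy]pent-1-en-1-yl]oxolane; 18 (but-3-en-1-yn-1-yl)triisopropylsilane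
Product: 19 (2R,3R,5S)-3-bromo-5-[(1R,3Z)-1-chloro-6-(triisopropylsilyl)hex-3-en-5-yn-1-yl]-2-[(1Z,3S)-3-[(tert-butyldimethylsilyl)oxy]pent-1-en-1-yl]oxolane
Conditions: 18 (4 equiv), second-generation Grubbs catalyst RuCl2(=CHPh)(H2IMes)(PCy3) (10 mol%), CH2Cl2, 40 °C
Reagents that add atoms: none
Why: Olefin cross-metathesis of a terminal alkene with a conjugated enyne is kinetically Z-selective because the slim alkynyl group tolerates the cis arrangement in the ruthenacyclobutane, and the internal C11=C12 alkene, flanked by two branched carbons, does not react.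

Step 12
Reactants: 19 (2R,3R,5S)-3-bromo-5-[(1R,3Z)-1-chloro-6-(triisopropylsilyl)hex-3-en-5-yn-1-yl]-2-[(1Z,3S)-3-[(tert-butyldimethylsilyl)oxy]pent-1-en-1-yl]oxolane
Product: 20 (1Z,3S)-1-{(2R,3R,5S)-3-bromo-5-[(1R,3Z)-1-chlorohex-3-en-5-yn-1-yl]oxolan-2-yl}pent-1-en-3-ol
Conditions: n-Bu4NF, AcOH, THF, 0 °C to rt
Reagents that add atoms: none
Why: Fluoride-mediated desilylation removes the O-silyl and the alkynyl C-silyl groups together, and acetic acid buffering suppresses E2 loss of HCl or HBr.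

Step 13
Reactants: 20 (1Z,3S)-1-{(2R,3R,5S)-3-bromo-5-[(1R,3Z)-1-chlorohex-3-en-5-yn-1-yl]oxolan-2-yl}pent-1-en-3-ol
Product: 22 (2R,3R,5S)-3-bromo-2-[(1Z,3R)-3-bromopent-1-en-1-yl]-5-[(1R,3Z)-1-chlorohex-3-en-5-yn-1-yl]oxolane, via alkoxyphosphonium bromide 21 (not isolated)
Conditions: CBr4, PPh3, 2,6-di-tert-butylpyridine, CH2Cl2, −20 to 0 °C
Reagents that add atoms: carbon tetrabromide, BrC(Br)(Br)Br
Why: Appel reaction: bromide displaces the alkoxyphosphonium group by SN2 with inversion (13S to 13R), and the SN2′ path is disfavoured because C11 is shielded by the ring.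

## Compound list

1 | pent-4-yn-1-ol | C#CCCCO | starting material
2 | 5-iodopent-4-yn-1-ol | OCCCC#CI | intermediate
3 | (Z)-5-iodopent-4-en-1-ol | OCCC/C=C\I | intermediate
4 | (S)-pent-1-yn-3-ol | CC[C@H](O)C#C | starting material
5 | tert-butyldimethyl{[(3S)-pent-1-yn-3-yl]oxy}silane | CC[C@H](O[Si](C)(C)C(C)(C)C)C#C | intermediate
6 | (4Z,8S)-8-[(tert-butyldimethylsilyl)oxy]dec-4-en-6-yn-1-ol | OCCC/C=C\C#C[C@@H](O[Si](C)(C)C(C)(C)C)CC | intermediate
7 | (4Z,8S)-8-[(tert-butyldimethylsilyl)oxy]dec-4-en-6-ynal | O=CCC/C=C\C#C[C@@H](O[Si](C)(C)C(C)(C)C)CC | intermediate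
8 | (2R,4Z,8S)-8-[(tert-butyldimethylsilyl)oxy]-2-chlorodec-4-en-6-ynal | O=C[C@H](Cl)C/C=C\C#C[C@@H](O[Si](C)(C)C(C)(C)C)CC | intermediate
9 | 2-{[(4S,5R,7Z,11S)-11-[(tert-butyldimethylsilyl)oxy]-5-chlorotrideca-1,7-dien-9-yn-4-yl]oxy}-4,4,5,5-tetramethyl-1,3,2-dioxaborolane (pinacol borate ester) | C=CC[C@H](OB1OC(C)(C)C(C)(C)O1)[C@H](Cl)C/C=C\C#C[C@@H](O[Si](C)(C)C(C)(C)C)CC | intermediate
10 | (4S,5R,7Z,11S)-11-[(tert-butyldimethylsilyl)oxy]-5-chlorotrideca-1,7-dien-9-yn-4-ol (anti-chlorohydrin) | C=CC[C@H](O)[C@H](Cl)C/C=C\C#C[C@@H](O[Si](C)(C)C(C)(C)C)CC | intermediate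
11 | (2S,3S)-2-(prop-2-en-1-yl)-3-[(2Z,6S)-6-[(tert-butyldimethylsilyl)oxy]oct-2-en-4-yn-1-yl]oxirane | C=CC[C@@H]1O[C@H]1C/C=C\C#C[C@@H](O[Si](C)(C)C(C)(C)C)CC | intermediate
12 | bromonium ion of 11 across C9–C10 (C8 and C11 cis on the three-membered ring) | C=CC[C@@H]1O[C@H]1C[C@H]2[Br+][C@H]2C#C[C@@H](O[Si](C)(C)C(C)(C)C)CC | intermediate
13 | epoxonium ion (2-oxoniabicyclo[3.1.0]hexane; O+ bonded to C6, C7 and C10; Br at C9 cis to the alkynyl group at C10; C6 on the opposite face) | C=CC[C@@H]1[O+]2[C@H]1C[C@@H](Br)[C@H]2C#C[C@@H](O[Si](C)(C)C(C)(C)C)CC | intermediate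
14 | (2R,3R,5S)-3-bromo-5-[(1R)-1-chlorobut-3-en-1-yl]-2-[(3S)-3-[(tert-butyldimethylsilyl)oxy]pent-1-yn-1-yl]oxolane | C=CC[C@@H](Cl)[C@@H]1C[C@@H](Br)[C@@H](C#C[C@@H](O[Si](C)(C)C(C)(C)C)CC)O1 | intermediate
15 | (2R,3R,5S)-3-bromo-5-[(1R)-1-chlorobut-3-en-1-yl]-2-[(1Z,3S)-3-[(tert-butyldimethylsilyl)oxy]pent-1-en-1-yl]oxolane | C=CC[C@@H](Cl)[C@@H]1C[C@@H](Br)[C@@H](/C=C\[C@@H](O[Si](C)(C)C(C)(C)C)CC)O1 | intermediate
16 | ethynyltriisopropylsilane | C#C[Si](C(C)C)(C(C)C)C(C)C | starting material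
17 | bromoethene | C=CBr | starting material
18 | (but-3-en-1-yn-1-yl)triisopropylsilane | C=CC#C[Si](C(C)C)(C(C)C)C(C)C | intermediate
19 | (2R,3R,5S)-3-bromo-5-[(1R,3Z)-1-chloro-6-(triisopropylsilyl)hex-3-en-5-yn-1-yl]-2-[(1Z,3S)-3-[(tert-butyldimethylsilyl)oxy]pent-1-en-1-yl]oxolane | CC(C)[Si](C(C)C)(C(C)C)C#C/C=C\C[C@@H](Cl)[C@@H]1C[C@@H](Br)[C@@H](/C=C\[C@@H](O[Si](C)(C)C(C)(C)C)CC)O1 | intermediate
20 | (1Z,3S)-1-{(2R,3R,5S)-3-bromo-5-[(1R,3Z)-1-chlorohex-3-en-5-yn-1-yl]oxolan-2-yl}pent-1-en-3-ol | C#C/C=C\C[C@@H](Cl)[C@@H]1C[C@@H](Br)[C@@H](/C=C\[C@@H](O)CC)O1 | intermediate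
21 | {[(1Z,3S)-1-{(2R,3R,5S)-3-bromo-5-[(1R,3Z)-1-chlorohex-3-en-5-yn-1-yl]oxolan-2-yl}pent-1-en-3-yl]oxy}triphenylphosphonium bromide | C#C/C=C\C[C@@H](Cl)[C@@H]1C[C@@H](Br)[C@@H](/C=C\[C@@H](O[P+](c2ccccc2)(c2ccccc2)c2ccccc2)CC)O1.[Br-] | intermediate
22 | (2R,3R,5S)-3-bromo-2-[(1Z,3R)-3-bromopent-1-en-1-yl]-5-[(1R,3Z)-1-chlorohex-3-en-5-yn-1-yl]oxolane | C#C/C=C\C[C@@H](Cl)[C@@H]1C[C@@H](Br)[C@@H](/C=C\[C@H](Br)CC)O1 | target

## Step count and risks

Total steps: 13. Longest linear sequence: 11 (steps 1, 2, 4, 5, 6, 7, 8, 9, 11, 12, 13).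

The three steps most likely to fail:

**Step 8 (the proposed new cascade).** The risks are direct bromochlorination of an alkene, opening of the epoxonium ion at C7 to give an oxane, and incomplete 2,5-trans selectivity. The fallback uses known chemistry, sets out from 11 and comes back at 14. Epoxide 11 is opened with pyridinium chloride in CH2Cl2 to a roughly 1:1 mixture of chlorohydrin 10, which is returned to 11 with K2CO3/MeOH, and the regioisomeric (4R,5S,7Z,11S)-11-[(tert-butyldimethylsilyl)oxy]-4-chlorotrideca-1,7-dien-9-yn-5-ol F1. Hydroxyl-directed, catalyst-controlled epoxidation of the homoallylic (Z)-alkene of F1 (VO(OiPr)3, chiral bishydroxamic acid ligand, cumene hydroperoxide) gives the cis-epoxy alcohol (1S,2R)-2-chloro-1-{[(2R,3S)-3-[(3S)-3-[(tert-butyldimethylsilyl)oxy]pent-1-yn-1-yl]oxiran-2-yl]methyl}pent-4-en-1-ol F2. Camphorsulfonic acid then triggers 5-endo opening at the propargylic carbon with inversion to give (2R,3R,5S)-5-[(1R)-1-chlorobut-3-en-1-yl]-2-[(3S)-3-[(tert-butyldimethylsilyl)oxy]pent-1-yn-1-yl]oxolan-3-ol F3, whose hydroxyl is cis to the alkynyl group. Mitsunobu inversion (4-nitrobenzoic acid, PPh3, DIAD) gives the (2R,3S,5S)-oxolan-3-yl 4-nitrobenzoate F4, methanolysis (K2CO3, MeOH) gives the (2R,3S,5S)-oxolan-3-ol F5, and SN2 bromination (CBr4, P(n-C8H17)3, PhMe, 70 °C) returns 14.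

**Step 11 (Z-selectivity of the enyne cross-metathesis).** The fallback sets out from 15 and comes back at 19. Z-selective cross-metathesis of 15 with (Z)-1,2-dichloroethene, catalysed by a molybdenum monoaryloxide pyrrolide alkylidene Mo(NC6F5)(CHCMe2Ph)(2,5-dimethylpyrrolide)(OAr), gives (2R,3R,5S)-3-bromo-5-[(1R,3Z)-1,4-dichlorobut-3-en-1-yl]-2-[(1Z,3S)-3-[(tert-butyldimethylsilyl)oxy]pent-1-en-1-yl]oxolane F6. Sonogashira coupling of F6 with ethynyltriisopropylsilane 16 (PdCl2(PhCN)2, CuI, piperidine) then gives 19 with retention of the Z geometry.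

**Step 13 (SN2 against SN2′ or ionisation at the (Z)-allylic carbinol).** The fallback sets out from 20 and comes back at 22. It replaces oxyphosphonium activation by sulfonate displacement: MsCl and Et3N in CH2Cl2 at −40 °C give (1Z,3S)-1-{(2R,3R,5S)-3-bromo-5-[(1R,3Z)-1-chlorohex-3-en-5-yn-1-yl]oxolan-2-yl}pent-1-en-3-yl methanesulfonate F7, which is displaced in the same flask by LiBr in THF at −20 °C with inversion.

Further compounds
F1 | step 8 | (4R,5S,7Z,11S)-11-[(tert-butyldimethylsilyl)oxy]-4-chlorotrideca-1,7-dien-9-yn-5-ol | C=CC[C@@H](Cl)[C@@H](O)C/C=C\C#C[C@@H](O[Si](C)(C)C(C)(C)C)CC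
F2 | step 8 | (1S,2R)-2-chloro-1-{[(2R,3S)-3-[(3S)-3-[(tert-butyldimethylsilyl)oxy]pent-1-yn-1-yl]oxiran-2-yl]methyl}pent-4-en-1-ol | C=CC[C@@H](Cl)[C@@H](O)C[C@H]1O[C@H]1C#C[C@@H](O[Si](C)(C)C(C)(C)C)CC
F3 | step 8 | (2R,3R,5S)-5-[(1R)-1-chlorobut-3-en-1-yl]-2-[(3S)-3-[(tert-butyldimethylsilyl)oxy]pent-1-yn-1-yl]oxolan-3-ol | C=CC[C@@H](Cl)[C@@H]1C[C@@H](O)[C@@H](C#C[C@@H](O[Si](C)(C)C(C)(C)C)CC)O1
F4 | step 8 | (2R,3S,5S)-5-[(1R)-1-chlorobut-3-en-1-yl]-2-[(3S)-3-[(tert-butyldimethylsilyl)oxy]pent-1-yn-1-yl]oxolan-3-yl 4-nitrobenzoate | C=CC[C@@H](Cl)[C@@H]1C[C@H](OC(=O)c2ccc(cc2)[N+](=O)[O-])[C@@H](C#C[C@@H](O[Si](C)(C)C(C)(C)C)CC)O1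
F5 | step 8 | (2R,3S,5S)-5-[(1R)-1-chlorobut-3-en-1-yl]-2-[(3S)-3-[(tert-butyldimethylsilyl)oxy]pent-1-yn-1-yl]oxolan-3-ol | C=CC[C@@H](Cl)[C@@H]1C[C@H](O)[C@@H](C#C[C@@H](O[Si](C)(C)C(C)(C)C)CC)O1
F6 | step 11 | (2R,3R,5S)-3-bromo-5-[(1R,3Z)-1,4-dichlorobut-3-en-1-yl]-2-[(1Z,3S)-3-[(tert-butyldimethylsilyl)oxy]pent-1-en-1-yl]oxolane | Cl/C=C\C[C@@H](Cl)[C@@H]1C[C@@H](Br)[C@@H](/C=C\[C@@H](O[Si](C)(C)C(C)(C)C)CC)O1
F7 | step 13 | (1Z,3S)-1-{(2R,3R,5S)-3-bromo-5-[(1R,3Z)-1-chlorohex-3-en-5-yn-1-yl]oxolan-2-yl}pent-1-en-3-yl methanesulfonate | C#C/C=C\C[C@@H](Cl)[C@@H]1C[C@@H](Br)[C@@H](/C=C\[C@@H](OS(C)(=O)=O)CC)O1
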